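**Retrosynthetic overview**

1. Target 21 ⇐ phenol unmasking of 20 ⇐ C5–O bond: γ-aroyloxylation of enone 15 with peroxide 17 (new reaction; makes the ester bond and sets C5).
2. 15 ⇐ correction of C1 (desilylation, oxidation, α-face hydride reduction) and acetylation of bicyclic enone 11.
3. 11 (seven-membered ring, formed second) ⇐ intramolecular aldol condensation of keto aldehyde 10 ⇐ double ozonolysis of diene 9.
4. 9 ⇐ isopropyl addition to cyclopentanone 8 ⇐ conjugate methylation/enolate allylation of enone 4 (sets C10 and C4).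
5. 4 ⇐ conjugate addition/dehydrogenation on (R)-4-silyloxycyclopentenone 1 (five-membered ring bought; its C1 centre relays all later stereochemistry).

Convention and assumption: route numbering is C1 = CH–O next to the quaternary carbon, C2 = CH2, C3 = C(OH)iPr, C4 = ring-fusion CH, C5 = CH–O(aroyl), C6=C7(Me), C8 = C=O, C9 = CH2, C10 = C–Me; β is the face of the C10 methyl; the target is then (1S,3S,4R,5R,10S); 1 and 2 are taken as catalogue chemicals.

**Step 1**
Reactants: 1 (R)-4-[(tert-butyldimethylsilyl)oxy]cyclopent-2-en-1-one; 2 2-(chloromethyl)but-1-ene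
Product: 4 (R)-4-[(tert-butyldimethylsilyl)oxy]-3-(2-methylenebutyl)cyclopent-2-en-1-one, via enol silane 3 (not isolated)
Conditions: 2, Mg, THF; CuBr·SMe2, Me3SiCl, THF, −78 °C; filter, concentrate; Pd(OAc)2 (10 mol %), O2, DMSO, rt
Reagents that add atoms: trimethylsilyl chloride, C[Si](C)(C)Cl (silyl group only in 3)
Why: Copper-mediated conjugate addition of the allylic Grignard reagent with in situ silylation, then Saegusa–Ito-type dehydrogenation of enol silane 3, returns the enone with the C9–C8 unit on C10; only the C1 centre of 1 survives.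

**Step 2**
Reactants: 4 (R)-4-[(tert-butyldimethylsilyl)oxy]-3-(2-methylenebutyl)cyclopent-2-en-1-one; 5 allyl bromide
Product: 8 (2S,3S,4R)-2-allyl-4-[(tert-butyldimethylsilyl)oxy]-3-methyl-3-(2-methylenebutyl)cyclopentan-1-one, via enol silane 6 (not isolated), via lithium enolate 7 (not isolated)
Conditions: MeMgBr, CuBr·SMe2 (10 mol %), Me3SiCl, HMPA, THF, −78 °C; concentrate; MeLi, THF, 0 °C; then 5, HMPA, −78 to −20 °C
Reagents that add atoms: methylmagnesium bromide, C[Mg]Br; trimethylsilyl chloride, C[Si](C)(C)Cl (silyl group only in 6); methyllithium, [Li]C (lithium only in 7)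
Why: Copper-catalysed Grignard 1,4-addition puts methyl on C10 anti to the C1 silyloxy group (quaternary centre, methyl β), and the regiospecific lithium enolate is allylated at C4 from the β face, anti to the α side chain and α silyloxy group (tandem conjugate addition–enolate alkylation), which fixes the trans ring-fusion relationship.

**Step 3**
Reactants: 8 (2S,3S,4R)-2-allyl-4-[(tert-butyldimethylsilyl)oxy]-3-methyl-3-(2-methylenebutyl)cyclopentan-1-one
Product: 9 (1S,2S,3S,4R)-2-allyl-4-[(tert-butyldimethylsilyl)oxy]-3-methyl-3-(2-methylenebutyl)-1-(propan-2-yl)cyclopentan-1-ol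
Conditions: iPrMgCl, LaCl3·2LiCl, THF, −20 °C; aq. NH4Cl
Reagents that add atoms: isopropylmagnesium chloride, CC(C)[Mg]Cl
Why: Lanthanide-promoted Grignard 1,2-addition (suppresses enolisation and β-hydride reduction) in which isopropyl attacks anti to the vicinal C4 allyl group and the β methyl, giving the 3β-hydroxy-3α-isopropyl carbinol.

**Step 4**
Reactants: 9 (1S,2S,3S,4R)-2-allyl-4-[(tert-butyldimethylsilyl)oxy]-3-methyl-3-(2-methylenebutyl)-1-(propan-2-yl)cyclopentan-1-ol
Product: 10 keto aldehyde: the cyclopentanol of 9 carrying CH2CHO at C4 and CH2C(=O)CH2CH3 at C10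
Conditions: O3, CH2Cl2/MeOH, −78 °C; Me2S, −78 °C to rt
Reagents that add atoms: ozone, [O-][O+]=O
Why: Ozonolysis with reductive work-up cleaves the allyl group to the C6 aldehyde and the 1,1-disubstituted alkene to the C8 ethyl ketone without touching a stereocentre (10 equilibrates with its C3–O–C6 lactol).

**Step 5**
Reactants: 10 keto aldehyde
Product: 11 1α-[(tert-butyldimethylsilyl)oxy]-3β-hydroxy-3α-isopropyl-7,10β-dimethyl-4αH-bicyclo[5.3.0]dec-6-en-8-one (route numbering; trans-fused)
Conditions: Bn2NH·CF3CO2H, benzene, 50 °C, 0.01 M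
Reagents that add atoms: none
Why: Amine-salt-mediated intramolecular aldol condensation in which C7 of the ethyl ketone adds to the C6 aldehyde and water is lost; this is the only strain-free closure, because attack through C9 or C5 would give a trans-fused bicyclo[3.3.0]octane.

**Step 6**
Reactants: 11 silyl ether enone
Product: 12 1α,3β-dihydroxy-3α-isopropyl-7,10β-dimethyl-4αH-bicyclo[5.3.0]dec-6-en-8-one
Conditions: HF·pyridine, THF, 0 °C to rt
Reagents that add atoms: none
Why: Fluoride cleavage of the secondary silyl ether under acidic conditions spares the tertiary alcohol and avoids base-induced conjugate addition of the C3 hydroxyl to the enone.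

**Step 7**
Reactants: 12 diol enone
Product: 13 3β-hydroxy-3α-isopropyl-7,10β-dimethyl-4αH-bicyclo[5.3.0]dec-6-ene-1,8-dione
Conditions: Dess–Martin periodinane, NaHCO3, CH2Cl2, 0 °C
Reagents that add atoms: none
Why: Dess–Martin oxidation of the only secondary alcohol gives the C1 ketone and deletes the C1 centre that served as the stereochemical relay.

**Step 8**
Reactants: 13 diketone
Product: 14 1β,3β-dihydroxy-3α-isopropyl-7,10β-dimethyl-4αH-bicyclo[5.3.0]dec-6-en-8-one
Conditions: NaBH4, MeOH/CH2Cl2, −40 °C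
Reagents that add atoms: none
Why: Borohydride reduction is selective for the saturated cyclopentanone over the conjugated C8 ketone, and hydride attacks C1 from the α face, anti to the angular methyl on the adjacent quaternary carbon (the sense known for steroid 17-ketones), giving the 1β-alcohol.

**Step 9**
Reactants: 14 1β-alcohol
Product: 15 1β-acetoxy-3β-hydroxy-3α-isopropyl-7,10β-dimethyl-4αH-bicyclo[5.3.0]dec-6-en-8-one
Conditions: Ac2O, pyridine, DMAP (cat.), CH2Cl2, 0 °C
Reagents that add atoms: acetic anhydride, CC(=O)OC(C)=O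
Why: DMAP-catalysed acylation of the secondary alcohol; the hindered tertiary alcohol does not react.

**Step 10**
Reactants: 16 4-acetoxybenzoic acid (2 equiv; both aroyl groups of 17 come from it)
Product: 17 bis(4-acetoxybenzoyl) peroxide
Conditions: 16 (2.0 equiv), urea·H2O2 (1.0 equiv H2O2), DCC (2.0 equiv), CH2Cl2, −10 to 0 °C; filter off the urea, crystallise cold
Reagents that add atoms: 4-acetoxybenzoic acid (second equivalent of 16), CC(=O)Oc1ccc(cc1)C(=O)O; hydrogen peroxide (from urea·H2O2), OO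
Why: Carbodiimide-mediated dehydrative coupling in which each of two acid molecules is activated as its O-acylisourea and acylates one oxygen of hydrogen peroxide (2 ArCO2H + H2O2 + 2 DCC → ArC(O)OOC(O)Ar + 2 dicyclohexylurea), giving the symmetrical diaroyl peroxide under neutral anhydrous conditions that leave the aryl acetates intact.

**Step 11**
Reactants: 15 enone acetate; 17 bis(4-acetoxybenzoyl) peroxide
Product: 20 1β-acetoxy-3β-hydroxy-3α-isopropyl-7,10β-dimethyl-8-oxo-4αH-bicyclo[5.3.0]dec-6-en-5α-yl 4-acetoxybenzoate, via dienol silane 18 (not isolated), via silyl ether 19 (not isolated)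
Conditions: Me3SiOTf, Et3N, CH2Cl2, 0 °C; pentane, filter, concentrate; 17, Cu(OTf)2 (10 mol %), CH2Cl2, −40 °C; 1 M HCl, THF, 0 °C
Reagents that add atoms: trimethylsilyl trifluoromethanesulfonate, C[Si](C)(C)OS(=O)(=O)C(F)(F)F (silyl groups only in 18 and 19)
Why: Proposed new method: vinylogous (γ-selective) electrophilic aroyloxylation of a 1-silyloxy-1,3-diene by a Lewis-acid-activated diaroyl peroxide – the linear dienol silane 18 has its largest HOMO coefficient at C5, which attacks one peroxide oxygen of 17 (O–O bond activated by Cu(OTf)2, divalent copper, on the carbonyl groups) from the α face, anti to the C4–C3 bond and the C10 methyl, and the expelled carboxylate removes the silyl group from the oxocarbenium ion, so the C5–O ester bond and the 5R centre form in one event; the closest known reactions are the vinylogous Rubottom oxidation of silyl dienol ethers with peracids and the α-benzoyloxylation of enamines and β-keto esters with dibenzoyl peroxide.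

**Step 12**
Reactants: 20 aryl acetate
Product: 21 target, (1S,3S,4R,5R,10S)-1-acetoxy-3-hydroxy-3-isopropyl-7,10-dimethyl-8-oxobicyclo[5.3.0]dec-6-en-5-yl 4-hydroxybenzoate (route numbering)
Conditions: NH4OAc, MeOH, rt
Reagents that add atoms: none
Why: Chemoselective transesterification: the aryl acetate (phenoxide leaving group) is methanolysed much faster than the alkyl acetate at C1 or the benzoate at C5, and no stereocentre is touched.

**Compound list**

1 | (R)-4-[(tert-butyldimethylsilyl)oxy]cyclopent-2-en-1-one | CC(C)(C)[Si](C)(C)O[C@@H]1CC(=O)C=C1 | starting material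
2 | 2-(chloromethyl)but-1-ene | CCC(=C)CCl | starting material
3 | (3R,4R)-4-(tert-butyldimethylsilyloxy)-3-(2-methylenebutyl)-1-(trimethylsilyloxy)cyclopent-1-ene (3,4-trans) | CC(C)(C)[Si](C)(C)O[C@@H]1CC(O[Si](C)(C)C)=C[C@H]1CC(=C)CC | intermediate
4 | (R)-4-[(tert-butyldimethylsilyl)oxy]-3-(2-methylenebutyl)cyclopent-2-en-1-one | CC(C)(C)[Si](C)(C)O[C@@H]1CC(=O)C=C1CC(=C)CC | intermediate
5 | allyl bromide (3-bromoprop-1-ene) | C=CCBr | starting material
6 | (3S,4R)-4-(tert-butyldimethylsilyloxy)-3-methyl-3-(2-methylenebutyl)-1-(trimethylsilyloxy)cyclopent-1-ene (methyl trans to OTBS) | CC(C)(C)[Si](C)(C)O[C@@H]1CC(O[Si](C)(C)C)=C[C@]1(C)CC(=C)CC | intermediate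
7 | lithium enolate corresponding to 6 | CC(C)(C)[Si](C)(C)O[C@@H]1CC([O-])=C[C@]1(C)CC(=C)CC.[Li+] | intermediate
8 | (2S,3S,4R)-2-allyl-4-[(tert-butyldimethylsilyl)oxy]-3-methyl-3-(2-methylenebutyl)cyclopentan-1-one (allyl cis to methyl, trans to OTBS and to the side chain) | CC(C)(C)[Si](C)(C)O[C@@H]1CC(=O)[C@@H](CC=C)[C@]1(C)CC(=C)CC | intermediate
9 | (1S,2S,3S,4R)-2-allyl-4-[(tert-butyldimethylsilyl)oxy]-3-methyl-3-(2-methylenebutyl)-1-(propan-2-yl)cyclopentan-1-ol (OH cis to allyl and methyl) | CC(C)(C)[Si](C)(C)O[C@@H]1C[C@](O)(C(C)C)[C@@H](CC=C)[C@]1(C)CC(=C)CC | intermediate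
10 | keto aldehyde: cyclopentanol of 9 with CH2CHO at C4 and CH2C(=O)CH2CH3 at C10 | CC(C)(C)[Si](C)(C)O[C@@H]1C[C@](O)(C(C)C)[C@@H](CC=O)[C@]1(C)CC(=O)CC | intermediate
11 | 1α-[(tert-butyldimethylsilyl)oxy]-3β-hydroxy-3α-isopropyl-7,10β-dimethyl-4αH-bicyclo[5.3.0]dec-6-en-8-one | CC(C)(C)[Si](C)(C)O[C@@H]1C[C@](O)(C(C)C)[C@H]2CC=C(C)C(=O)C[C@]12C | intermediate
12 | 1α,3β-dihydroxy-3α-isopropyl-7,10β-dimethyl-4αH-bicyclo[5.3.0]dec-6-en-8-one | O[C@@H]1C[C@](O)(C(C)C)[C@H]2CC=C(C)C(=O)C[C@]12C | intermediate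
13 | 3β-hydroxy-3α-isopropyl-7,10β-dimethyl-4αH-bicyclo[5.3.0]dec-6-ene-1,8-dione | O=C1C[C@](O)(C(C)C)[C@H]2CC=C(C)C(=O)C[C@]12C | intermediate
14 | 1β,3β-dihydroxy-3α-isopropyl-7,10β-dimethyl-4αH-bicyclo[5.3.0]dec-6-en-8-one | O[C@H]1C[C@](O)(C(C)C)[C@H]2CC=C(C)C(=O)C[C@]12C | intermediate
15 | 1β-acetoxy-3β-hydroxy-3α-isopropyl-7,10β-dimethyl-4αH-bicyclo[5.3.0]dec-6-en-8-one | CC(=O)O[C@H]1C[C@](O)(C(C)C)[C@H]2CC=C(C)C(=O)C[C@]12C | intermediate
16 | 4-acetoxybenzoic acid | CC(=O)Oc1ccc(cc1)C(=O)O | starting material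
17 | bis(4-acetoxybenzoyl) peroxide | CC(=O)Oc1ccc(cc1)C(=O)OOC(=O)c1ccc(OC(C)=O)cc1 | intermediate
18 | 1β-acetoxy-3α-isopropyl-7,10β-dimethyl-3β,8-bis(trimethylsilyloxy)-4αH-bicyclo[5.3.0]deca-5,7-diene | CC(=O)O[C@H]1C[C@](O[Si](C)(C)C)(C(C)C)[C@H]2C=CC(C)=C(O[Si](C)(C)C)C[C@]12C | intermediate
19 | 3-O-trimethylsilyl ether of 20 | CC(=O)O[C@H]1C[C@](O[Si](C)(C)C)(C(C)C)[C@H]2[C@H](OC(=O)c3ccc(OC(C)=O)cc3)C=C(C)C(=O)C[C@]12C | intermediate
20 | 1β-acetoxy-3β-hydroxy-3α-isopropyl-7,10β-dimethyl-8-oxo-4αH-bicyclo[5.3.0]dec-6-en-5α-yl 4-acetoxybenzoate | CC(=O)O[C@H]1C[C@](O)(C(C)C)[C@H]2[C@H](OC(=O)c3ccc(OC(C)=O)cc3)C=C(C)C(=O)C[C@]12C | intermediate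
21 | (1S,3S,4R,5R,10S)-1-acetoxy-3-hydroxy-3-isopropyl-7,10-dimethyl-8-oxobicyclo[5.3.0]dec-6-en-5-yl 4-hydroxybenzoate (route numbering) | CC(=O)O[C@H]1C[C@](O)(C(C)C)[C@H]2[C@H](OC(=O)c3ccc(O)cc3)C=C(C)C(=O)C[C@]12C | target

**Totals**

Total step count: 12. Longest linear sequence: 11 steps (steps 1–9, 11, 12).

**Three steps most likely to fail, with fallbacks**

Step 11 (the new C–O bond formation). The risks are formation of the α′-enol silane instead of the linear dienol silane, attack at C7, radical decomposition of 17, and incomplete α-face selectivity. The known-chemistry fallback sets out from 15 and comes back at 20. 15 is converted to dienol silane 18 as above. Dye-sensitised photooxygenation (O2, tetraphenylporphyrin, visible light, CH2Cl2, −78 °C) adds singlet oxygen across C5/C8 from the α face, and silyl migration gives silyl peroxide F1. PPh3 followed by dilute HCl gives γ-hydroxy enone F2 (5α-OH). Acylation with commercial 4-acetoxybenzoyl chloride (pyridine, DMAP, CH2Cl2) gives 20.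

Step 5 (seven-membered aldol condensation). The risks are slow closure, masking of the aldehyde as a lactol, and oligomers. The fallback sets out from 9 and comes back at 11, closing the ring by olefin metathesis instead. mCPBA (1 equiv, NaHCO3, CH2Cl2, 0 °C) epoxidises the more electron-rich 1,1-disubstituted alkene to epoxide F3. H5IO6 (THF/H2O) cleaves it to ethyl ketone F4 with the allyl group intact. LiN(SiMe3)2 then dimethylmethyleneiminium iodide gives Mannich base F5 at C7 (C9 is neopentyl), and MeI/NaHCO3 eliminates to isopropenyl ketone F6. Second-generation Hoveyda–Grubbs catalyst (toluene, 80 °C, 2 mM) then gives 11.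

Step 2 (quaternary centre next to a silyloxy carbon, and substrate-controlled facial selectivity of the allylation). The fallback sets out from 4 and comes back at 8. Lithium enolate 7 is generated as in step 2 and O-acylated with allyl chloroformate to allyl enol carbonate F7. F7 then undergoes decarboxylative allylation with Pd2(dba)3 and a chiral Trost bisphosphine ligand chosen to deliver the allyl group to the β face (catalyst control, Tsuji–Trost reaction).

**Further compounds**

F1 | step 11 | 1β-acetoxy-3α-isopropyl-7,10β-dimethyl-3β-(trimethylsilyloxy)-5α-(trimethylsilylperoxy)-4αH-bicyclo[5.3.0]dec-6-en-8-one | CC(=O)O[C@H]1C[C@](O[Si](C)(C)C)(C(C)C)[C@H]2[C@H](OO[Si](C)(C)C)C=C(C)C(=O)C[C@]12C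
F2 | step 11 | 1β-acetoxy-3β,5α-dihydroxy-3α-isopropyl-7,10β-dimethyl-4αH-bicyclo[5.3.0]dec-6-en-8-one | CC(=O)O[C@H]1C[C@](O)(C(C)C)[C@H]2[C@H](O)C=C(C)C(=O)C[C@]12C
F3 | step 5 | epoxide of the 1,1-disubstituted alkene of 9 | CC(C)(C)[Si](C)(C)O[C@@H]1C[C@](O)(C(C)C)[C@@H](CC=C)[C@]1(C)CC1(CC)CO1
F4 | step 5 | ethyl ketone: cyclopentanol of 9 with CH2C(=O)CH2CH3 at C10 and the allyl group intact | CC(C)(C)[Si](C)(C)O[C@@H]1C[C@](O)(C(C)C)[C@@H](CC=C)[C@]1(C)CC(=O)CC
F5 | step 5 | Mannich base of F4 (CH2NMe2 at C7) | CC(C)(C)[Si](C)(C)O[C@@H]1C[C@](O)(C(C)C)[C@@H](CC=C)[C@]1(C)CC(=O)C(C)CN(C)C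
F6 | step 5 | isopropenyl ketone derived from F5 | CC(C)(C)[Si](C)(C)O[C@@H]1C[C@](O)(C(C)C)[C@@H](CC=C)[C@]1(C)CC(=O)C(C)=C
F7 | step 2 | allyl enol carbonate of enolate 7 | CC(C)(C)[Si](C)(C)O[C@@H]1CC(OC(=O)OCC=C)=C[C@]1(C)CC(=C)CC
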